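Slowness was the worry with the teal charge, whose substrate stands at 0.180 M, less than the 0.600 M of the violet run, and I wanted one number to say how far that flask gets in 61 min.

the same everywhere: catalyst 0.0480 M
- violet: substrate 0.600 M; coupling partner 0.900 M
- red: substrate 0.600 M; coupling partner 0.900 M; product 0.180 M
- green: substrate 0.600 M; coupling partner 2.70 M
- teal: substrate 0.180 M; coupling partner 0.480 M; time 61 min

| run | time / min | [product] / M |
|---|---|---|
| violet run | 3.5 | 0.0453 |
| violet run | 11 | 0.1314 |
| violet run | 20 | 0.2194 |
| violet run | 32 | 0.3099 |
| violet run | 46 | 0.3851 |
| violet run | 61 | 0.4402 |
| red run | 3.5 | 0.2372 |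
| red run | 11 | 0.3424 |
| red run | 20 | 0.4414 |
| red run | 32 | 0.5307 |
| red run | 46 | 0.6055 |
| red run | 61 | 0.6511 |
| green run | 3.5 | 0.1308 |
| green run | 11 | 0.3504 |
| green run | 20 | 0.4950 |
| green run | 32 | 0.5680 |
| green run | 46 | 0.5924 |
| green run | 61 | 0.5986 |

(scatter of a reading: 0.002 M)

* apparent order in [coupling partner] of the starting rate, round the charge of the violet run (the rate where two percent of its substrate have turned into product)
* product in the teal run at 61 min, as a share of the substrate charged

- Overall: substrate + coupling partner -> product, with catalyst as catalyst.
- Constant volume, constant temperature.
- "The second partner" is coupling partner.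
- An order is taken over about fifteen percent of the charge, up and down.

I read the runs through the integrated second-order law in substrate and coupling partner, which gives a rate constant from a single reading. At 11 min the violet run gave 0.0271 M⁻¹ min⁻¹ at a mean product of 0.0657 M. The red run, having made 0.162 M by then, gave 0.0353 M⁻¹ min⁻¹ at 0.261 M, more than the violet run. The line through these two has a slope of 0.0423 M⁻² min⁻¹ and runs back to 0.0243 M⁻¹ min⁻¹ at no product. The green run then tested it independently, reading 0.0320 M⁻¹ min⁻¹ where the line says 0.0317 M⁻¹ min⁻¹, which makes the order in coupling partner 1.01 between the violet and green charges.

For the teal run I replaced the climbing constant by its mean, taking the mean product as 0.0450 M, a quarter of the substrate, which gives 0.0262 M⁻¹ min⁻¹. The clock number is that mean constant times the excess of coupling partner over substrate, the limiting reagent, times the time; it is the logarithm of how far the ratio of partner to substrate has grown. Here it came to 0.480, which solves to 49.6% of the substrate. As a test of the single mean, the constant at no product gives 47.3%, and the constant at twice my mean product gives 51.8%.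

The forecast gave an order of 0.98 (0.88 to 1.08) and 50.5% (46% to 55%), reading the seeded red run as “real product acceleration, not catalyst induction”. My 49.6% lies a little below its figure.

The flask gave an order of 1.0 and 49.7%, a clock number of 0.481.

    catalyst + substrate + coupling partner → product + catalyst (0.4038 M⁻² min⁻¹)
    substrate + coupling partner → product (0.004764 M⁻¹ min⁻¹)
    substrate + coupling partner + product → 2 product (0.04248 M⁻² min⁻¹)

The clock number also serves the green run: a quarter of its substrate turned means 0.231, and the line's constant at a mean product of 0.0750 M turns that into 4.00 min, against 4.01 min in the flask. The teal clock runs as far as it does partly because of the conversion of substrate and coupling partner that needs no catalyst. The teal run repeated without that step proves it: product at 61 min falls from 49.7% to 43.1%, a loss of 6.6 percentage points.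

The earlier runs and the new flask stem from a simulated flask on assumed constants; the scatter is artificial.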